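**Plan**

Numbering used below (xenicane): lactone O2–C1H2, C3=O, C4(=C12), ring fusion C4a/C11a, nine-membered ring C4a–C5–C6–C7–C8–C9–C10–C11–C11a, exocyclic C11=C19H2, side chain C12–C15.
Retrosynthetic cuts, in this order: C8–C9 epoxide (hydroxyl-directed epoxidation), C4=C12 (aldol condensation with an epoxy aldehyde), C11=C19 (ketone methylenation), C8=C9 (ring-closing metathesis) and C10–C11 (allylation), the lactone O2–C1 bond, C4a–C11a (radical conjugate addition), C4=C4a (Horner–Wadsworth–Emmons).
Enabling feature: C11a carries two one-carbon arms, the lactone O–CH2 (C1) and C11, and the C3 carboxyl lies five atoms from either; the C1–C11a–C11 unit is therefore brought in as an oxetane ring (C1–O–C11), and its opening by the C3 acid closes the δ-lactone, chooses between two diastereotopic CH2–O termini (C11a set trans to C4a) and releases C11 as CH2OH, later raised to C(=CH2).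
Forward order of rings: six-membered lactone first (key step), then the nine-membered carbocycle by metathesis across C8=C9, then the side chain at C4, last the ring epoxide.
Stereochemistry: C7 from (S)-linalool made by Sharpless epoxidation of geraniol; C4a from an oxazolidinone auxiliary; C11a from the key step; C13/C14 from a Sharpless kinetic resolution; C8/C9 from the C7 hydroxyl; 8Z from ring size and 12E from E1cB elimination.

Key step: step 11

Remark: the carbinol carbon made in step 14 (C11) and the two centers made in step 22 (C4, C12) are carried as epimer mixtures because each is destroyed again (steps 16 and 23); the SMILES of those compounds leave these centers open.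

**Route**

Step 1
Reactants: 1 geraniol
Product: 2 (2S,3S)-2,3-epoxygeraniol
Conditions: Ti(OiPr)4 (5 mol%), L-(+)-diethyl tartrate (6 mol%), t-BuOOH, 4 Å MS, CH2Cl2, −20 °C
Reagents that add atoms: tert-butyl hydroperoxide, CC(C)(C)OO
Why: Sharpless asymmetric epoxidation of an E-trisubstituted allylic alcohol, in which the L-(+)-tartrate–titanium complex delivers oxygen to one alkene face and sets both epoxide carbons as S (C3 is the future C7).

Step 2
Reactants: 2 (2S,3S)-2,3-epoxygeraniol
Product: 3 (2R,3S)-2-(iodomethyl)-3-methyl-3-(4-methylpent-3-en-1-yl)oxirane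
Conditions: I2, PPh3, imidazole, CH2Cl2, 0 °C
Reagents that add atoms: iodine, II
Why: Appel-type iodination of the primary alcohol by SN2 displacement at CH2, which leaves the epoxide and both stereocenters untouched.

Step 3
Reactants: 3 (2R,3S)-2-(iodomethyl)-3-methyl-3-(4-methylpent-3-en-1-yl)oxirane
Product: 4 (S)-linalool, (3S)-3,7-dimethylocta-1,6-dien-3-ol
Conditions: Zn dust, AcOH, EtOH, 23 °C
Reagents that add atoms: none
Why: Reductive fragmentation of a 2,3-epoxy iodide (zinc insertion into C–I, then β-elimination of the epoxide oxygen) gives the tertiary allylic alcohol, and the carbinol C–O bond is never broken, so its configuration is retained.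

Step 4
Reactants: 4 (S)-linalool
Product: 5 (S)-linalool triethylsilyl ether, triethyl{[(3S)-3,7-dimethylocta-1,6-dien-3-yl]oxy}silane
Conditions: Et3SiOTf, 2,6-lutidine, CH2Cl2, −78 → 0 °C
Reagents that add atoms: triethylsilyl trifluoromethanesulfonate, CC[Si](CC)(CC)OS(=O)(=O)C(F)(F)F
Why: Silylation of the hindered tertiary alcohol with the silyl triflate, which prevents lactol formation in step 5 and oxa-Michael cyclization onto the enoyl imide made in step 8.

Step 5
Reactants: 5 (S)-linalool triethylsilyl ether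
Product: 7 (4S)-4-methyl-4-(triethylsilyloxy)hex-5-enal, via secondary ozonide 6 (not isolated)
Conditions: O3 (1.0 equiv, titrated solution in CH2Cl2), −78 °C; then Me2S, −78 → 23 °C
Reagents that add atoms: ozone, [O-][O+]=O
Why: Chemoselective ozonolysis, in which the electron-rich trisubstituted alkene reacts far faster than the vinyl group next to the silyloxy-bearing quaternary carbon, and reduction of the ozonide gives the aldehyde whose carbonyl carbon becomes C4a.

Step 6
Reactants: 8 (4S)-4-(diphenylmethyl)-1,3-oxazolidin-2-one; 9 bromoacetyl bromide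
Product: 10 (4S)-3-(bromoacetyl)-4-(diphenylmethyl)-1,3-oxazolidin-2-one
Conditions: n-BuLi, THF, −78 °C; then 9, −78 → 0 °C
Reagents that add atoms: none
Why: N-acylation of the lithiated oxazolidinone at the acyl bromide, the more electrophilic of the two C–Br sites.

Step 7
Reactants: 10 (4S)-3-(bromoacetyl)-4-(diphenylmethyl)-1,3-oxazolidin-2-one
Product: 11 diethyl {2-[(4S)-4-(diphenylmethyl)-2-oxo-1,3-oxazolidin-3-yl]-2-oxoethyl}phosphonate
Conditions: P(OEt)3, 100 °C, neat
Reagents that add atoms: triethyl phosphite, CCOP(OCC)OCC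
Why: Michaelis–Arbuzov reaction of the α-bromo imide (SN2 by phosphorus, then dealkylation of the phosphonium salt by bromide).

Step 8
Reactants: 7 (4S)-4-methyl-4-(triethylsilyloxy)hex-5-enal; 11 diethyl {2-[(4S)-4-(diphenylmethyl)-2-oxo-1,3-oxazolidin-3-yl]-2-oxoethyl}phosphonate
Product: 12 (4S)-4-(diphenylmethyl)-3-[(2E,6S)-6-methyl-6-(triethylsilyloxy)octa-2,7-dienoyl]-1,3-oxazolidin-2-one
Conditions: LiCl, iPr2NEt, MeCN, 23 °C
Reagents that add atoms: none
Why: Horner–Wadsworth–Emmons olefination under mild lithium chloride/amine conditions, which gives the E-enoyl imide from an unbranched aliphatic aldehyde without touching the silyl ether.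

Step 9
Reactants: 12 (4S)-4-(diphenylmethyl)-3-[(2E,6S)-6-methyl-6-(triethylsilyloxy)octa-2,7-dienoyl]-1,3-oxazolidin-2-one; 13 3-iodooxetane
Product: 14 (4S)-4-(diphenylmethyl)-3-[(3R,6S)-6-methyl-3-(oxetan-3-yl)-6-(triethylsilyloxy)oct-7-enoyl]-1,3-oxazolidin-2-one
Conditions: Yb(OTf)3 (1 equiv), 13 (5 equiv), Bu3SnH (2 equiv), Et3B (0.5 equiv), air, CH2Cl2/THF (4:1), −78 °C
Reagents that add atoms: none
Why: Auxiliary-controlled radical conjugate addition (Giese reaction), in which the oxetan-3-yl radical adds to the β-carbon of the Yb-chelated s-cis enoyl imide on the face opposite the diphenylmethyl group, setting C4a, and Bu3SnH reduces the α-acyl radical before it can cyclize onto the remote vinyl group.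

Step 10
Reactants: 14 (4S)-4-(diphenylmethyl)-3-[(3R,6S)-6-methyl-3-(oxetan-3-yl)-6-(triethylsilyloxy)oct-7-enoyl]-1,3-oxazolidin-2-one
Product: 16 (3R,6S)-6-methyl-3-(oxetan-3-yl)-6-(triethylsilyloxy)oct-7-enoic acid, via peroxy acid 15 (not isolated)
Conditions: LiOH, H2O2, THF/H2O (3:1), 0 °C; then Na2SO3; acidification to pH 4 at 0 °C
Reagents that add atoms: hydrogen peroxide, OO
Why: Hydroperoxide cleavage of the N-acyl oxazolidinone at the exocyclic carbonyl followed by sulfite reduction of the peracid, under basic conditions that leave the oxetane and the silyl ether intact; the acid is used at once.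

Step 11
Reactants: 16 (3R,6S)-6-methyl-3-(oxetan-3-yl)-6-(triethylsilyloxy)oct-7-enoic acid
Product: 17 (4R,5R)-5-(hydroxymethyl)-4-[(3S)-3-methyl-3-(triethylsilyloxy)pent-4-en-1-yl]oxan-2-one (trans lactone)
Conditions: PhMe (0.02 M), 80 °C; then DBU (10 mol%), 23 °C
Reagents that add atoms: none
Why: The carboxylic acid hydrogen-bonds to and protonates the oxetane oxygen, and its carboxylate oxygen then opens the strained ring by SN2 attack at one CH2 (C1), which forms the O2–C1 bond and releases the former oxetane oxygen as the C11 hydroxyl. The closest known reaction type is the thermal isomerization of oxetane-carboxylic acids into hydroxymethyl lactones, an acid-promoted intramolecular oxetane opening by an oxygen nucleophile. The δ-lactone closes in the 6-exo-tet mode, since the breaking C1–O bond lies outside the new ring. The new stereocenter C11a arises from the choice between the two diastereotopic oxetane CH2 groups: in the chair-like transition state the four-membered ring holds the unattacked CH2 equatorial, so the C4a stereocenter decides the outcome by keeping its side chain equatorial, which leads to the trans-4,5-disubstituted lactone. The step needs this diastereotopic-group selectivity and it needs ring closure to win over oligomerization and over loss of the tertiary silyl ether; the first is reinforced by thermodynamics, because the two hydroxymethyl lactones interconvert by acyl transfer under catalytic DBU and the diequatorial trans isomer should be the more stable (any cis isomer can be resubmitted), and the second is secured by high dilution and the absence of any acid stronger than the substrate.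

Step 12
Reactants: 17 (4R,5R)-5-(hydroxymethyl)-4-[(3S)-3-methyl-3-(triethylsilyloxy)pent-4-en-1-yl]oxan-2-one
Product: 18 (4R,5R)-4-[(3S)-3-hydroxy-3-methylpent-4-en-1-yl]-5-(hydroxymethyl)oxan-2-one
Conditions: HF·pyridine, pyridine, THF, 0 → 23 °C
Reagents that add atoms: none
Why: Buffered fluoride cleavage of the tertiary silyl ether, which spares the lactone and frees the allylic hydroxyl that should activate the vinyl group in the metathesis of step 15.

Step 13
Reactants: 18 (4R,5R)-4-[(3S)-3-hydroxy-3-methylpent-4-en-1-yl]-5-(hydroxymethyl)oxan-2-one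
Product: 19 (3S,4R)-4-[(3S)-3-hydroxy-3-methylpent-4-en-1-yl]-6-oxooxane-3-carbaldehyde
Conditions: Dess–Martin periodinane, NaHCO3, CH2Cl2, 0 → 23 °C
Reagents that add atoms: none
Why: Dess–Martin oxidation of the primary alcohol under buffered, non-basic conditions, chosen because the β-acyloxy aldehyde would eliminate or epimerize with base, while the tertiary alcohol cannot be oxidized.

Step 14
Reactants: 19 (3S,4R)-4-[(3S)-3-hydroxy-3-methylpent-4-en-1-yl]-6-oxooxane-3-carbaldehyde; 20 allylboronic acid pinacol ester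
Product: 21 (4R,5S)-5-(1-hydroxybut-3-en-1-yl)-4-[(3S)-3-hydroxy-3-methylpent-4-en-1-yl]oxan-2-one (C11 epimers)
Conditions: 20 (1.5 equiv), CH2Cl2, 23 °C; aqueous NaHCO3 work-up
Reagents that add atoms: none
Why: Uncatalysed allylboration through a six-membered chair transition state is neutral and selective for the aldehyde over the lactone, and it supplies C10 and C9.

Step 15
Reactants: 21 (4R,5S)-5-(1-hydroxybut-3-en-1-yl)-4-[(3S)-3-hydroxy-3-methylpent-4-en-1-yl]oxan-2-one
Product: 22 (4aR,7S,8Z,11aS)-7,11-dihydroxy-7-methyl-4,4a,5,6,7,10,11,11a-octahydro-1H-cyclonona[c]pyran-3-one (C11 epimers)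
Conditions: second-generation Grubbs catalyst, (H2IMes)(PCy3)Cl2Ru=CHPh (10 mol%), 1,4-benzoquinone (20 mol%), PhMe (1 mM), 80 °C
Reagents that add atoms: none
Why: Ring-closing metathesis, in which the catalyst loads at the unhindered allyl group and closes onto the C8 vinyl group activated by its free allylic hydroxyl; the trans chains on the lactone are gauche and pre-organized, only a Z alkene fits the nine-membered ring, and C11 is still sp3 so no third alkene can divert the closure.

Step 16
Reactants: 22 (4aR,7S,8Z,11aS)-7,11-dihydroxy-7-methyl-4,4a,5,6,7,10,11,11a-octahydro-1H-cyclonona[c]pyran-3-one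
Product: 23 (4aR,7S,8Z,11aS)-7-hydroxy-7-methyl-4,4a,5,6,7,10-hexahydro-1H-cyclonona[c]pyran-3,11(11aH)-dione
Conditions: Dess–Martin periodinane, NaHCO3, CH2Cl2, 0 °C
Reagents that add atoms: none
Why: Dess–Martin oxidation of the secondary alcohol converges both C11 epimers to one ketone without moving the β,γ-alkene into conjugation or epimerizing C11a.

Step 17
Reactants: 23 (4aR,7S,8Z,11aS)-7-hydroxy-7-methyl-4,4a,5,6,7,10-hexahydro-1H-cyclonona[c]pyran-3,11(11aH)-dione
Product: 24 (4aR,7S,8Z,11aR)-7-hydroxy-7-methyl-11-methylidene-4,4a,5,6,7,10,11,11a-octahydro-1H-cyclonona[c]pyran-3-one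
Conditions: Zn, CH2Br2, TiCl4 (reagent pre-formed in THF), CH2Cl2, 0 → 23 °C
Reagents that add atoms: dibromomethane, BrCBr
Why: Takai–Lombardo methylenation is non-basic, so the β,γ-unsaturated β-acyloxy ketone should neither conjugate, epimerize nor eliminate, and the reagent leaves the lactone carbonyl alone.

Step 18
Reactants: 25 3-methylbut-2-enal; 26 vinylmagnesium bromide
Product: 27 rac-5-methylhexa-1,4-dien-3-ol
Conditions: THF, −78 → 0 °C; aqueous NH4Cl
Reagents that add atoms: none
Why: Grignard 1,2-addition to the enal gives the bis-allylic alcohol that carries C12–C15.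

Step 19
Reactants: 27 rac-5-methylhexa-1,4-dien-3-ol
Product: 28 (1S)-1-[(2S)-3,3-dimethyloxiran-2-yl]prop-2-en-1-ol
Conditions: Ti(OiPr)4 (15 mol%), L-(+)-diisopropyl tartrate (18 mol%), t-BuOOH (0.6 equiv), 4 Å MS, CH2Cl2, −20 °C
Reagents that add atoms: tert-butyl hydroperoxide, CC(C)(C)OO
Why: Sharpless kinetic resolution, in which the (S)-alcohol is the fast-reacting enantiomer with L-(+)-tartrate and is epoxidized at its trisubstituted alkene (far more nucleophilic than the vinyl group) to the erythro epoxy alcohol, fixing C13 and C14, while (R)-27 is left behind.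

Step 20
Reactants: 28 (1S)-1-[(2S)-3,3-dimethyloxiran-2-yl]prop-2-en-1-ol
Product: 29 triethyl({(1S)-1-[(2S)-3,3-dimethyloxiran-2-yl]prop-2-en-1-yl}oxy)silane
Conditions: Et3SiCl, imidazole, CH2Cl2, 0 °C
Reagents that add atoms: chlorotriethylsilane, CC[Si](Cl)(CC)CC
Why: Standard silylation of the secondary alcohol, needed so that the aldehyde of step 21 carries no free α-hydroxyl.

Step 21
Reactants: 29 triethyl({(1S)-1-[(2S)-3,3-dimethyloxiran-2-yl]prop-2-en-1-yl}oxy)silane
Product: 31 (2R)-2-[(2S)-3,3-dimethyloxiran-2-yl]-2-(triethylsilyloxy)acetaldehyde, via secondary ozonide 30 (not isolated)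
Conditions: O3, CH2Cl2, −78 °C; then PPh3, −78 → 0 °C
Reagents that add atoms: ozone, [O-][O+]=O
Why: Ozonolysis of the only alkene with neutral reductive work-up gives the α-silyloxy aldehyde without epimerizing C13 or opening the epoxide; it is used crude.

Step 22
Reactants: 24 (4aR,7S,8Z,11aR)-7-hydroxy-7-methyl-11-methylidene-4,4a,5,6,7,10,11,11a-octahydro-1H-cyclonona[c]pyran-3-one; 31 (2R)-2-[(2S)-3,3-dimethyloxiran-2-yl]-2-(triethylsilyloxy)acetaldehyde
Product: 32 β-hydroxy lactone: 24 bearing at C4 the group CH(OH)–CH(OSiEt3)–[(2S)-3,3-dimethyloxiran-2-yl] (13S,14S; C4 and C12 epimers)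
Conditions: LiN(iPr)2 (2.2 equiv), THF, −78 °C; then 31; AcOH quench at −78 °C
Reagents that add atoms: none
Why: Aldol addition of the lactone lithium enolate (the tertiary hydroxyl is carried as its alkoxide) to the aldehyde at low temperature, at the only enolizable position, C4.

Step 23
Reactants: 32 β-hydroxy lactone
Product: 34 (4E,4aS,7S,8Z,11aR)-4-{(2S)-2-[(2S)-3,3-dimethyloxiran-2-yl]-2-(triethylsilyloxy)ethylidene}-7-hydroxy-7-methyl-11-methylidene-4,4a,5,6,7,10,11,11a-octahydro-1H-cyclonona[c]pyran-3-one, via C12 acetate 33 (not isolated)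
Conditions: Ac2O, DMAP (cat.), pyridine, CH2Cl2, 0 °C; then DBU, PhMe, 0 → 23 °C
Reagents that add atoms: acetic anhydride, CC(=O)OC(C)=O (its acetyl group is carried by 33 only)
Why: Selective acetylation of the secondary carbinol (the tertiary C7 alcohol is inert under these conditions) followed by E1cB elimination through the lactone enolate, which should give the conjugated E-alkylidene, side chain anti to the carbonyl, as the thermodynamically preferred isomer.

Step 24
Reactants: 34 silyl-protected alkylidene lactone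
Product: 35 (4E,4aS,7S,8Z,11aR)-4-{(2S)-2-[(2S)-3,3-dimethyloxiran-2-yl]-2-hydroxyethylidene}-7-hydroxy-7-methyl-11-methylidene-4,4a,5,6,7,10,11,11a-octahydro-1H-cyclonona[c]pyran-3-one
Conditions: Bu4NF, AcOH (1:1), THF, 0 °C
Reagents that add atoms: none
Why: Fluoride desilylation buffered with acetic acid, so that the freed C13 alkoxide cannot trigger epoxide migration or attack the unsaturated lactone.

Step 25
Reactants: 35 dienyl diol
Product: 36 target CNP0147265.1, (4aS,7S,8R,9R,11aR,12E,13S,14S)-7,13-dihydroxy-8,9:14,15-diepoxy lactone (xenicane numbering)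
Conditions: VO(acac)2 (5 mol%), t-BuOOH (1.2 equiv), CH2Cl2, 0 → 23 °C
Reagents that add atoms: tert-butyl hydroperoxide, CC(C)(C)OO
Why: Hydroxyl-directed epoxidation, in which the vanadium alkoxide of the tertiary allylic C7 alcohol delivers oxygen to the syn face of the Z-C8=C9 alkene (cis-epoxy alcohol, as for medium-ring Z-allylic alcohols), setting C8 and C9; the conjugated C4=C12 alkene is too electron-poor and the C11=C19 alkene too remote to compete.

**Compound list**

1 | geraniol | CC(C)=CCC/C(C)=C/CO | starting material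
2 | (2S,3S)-2,3-epoxygeraniol | OC[C@@H]1O[C@@]1(C)CCC=C(C)C | intermediate
3 | (2R,3S)-2-(iodomethyl)-3-methyl-3-(4-methylpent-3-en-1-yl)oxirane | IC[C@@H]1O[C@@]1(C)CCC=C(C)C | intermediate
4 | (S)-linalool | C=C[C@@](C)(O)CCC=C(C)C | intermediate
5 | (S)-linalool triethylsilyl ether | C=C[C@@](C)(O[Si](CC)(CC)CC)CCC=C(C)C | intermediate
6 | 3,3-dimethyl-5-[(3S)-3-methyl-3-(triethylsilyloxy)pent-4-en-1-yl]-1,2,4-trioxolane (secondary ozonide) | C=C[C@@](C)(O[Si](CC)(CC)CC)CCC1OOC(C)(C)O1 | intermediate (not isolated)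
7 | (4S)-4-methyl-4-(triethylsilyloxy)hex-5-enal | C=C[C@@](C)(O[Si](CC)(CC)CC)CCC=O | intermediate
8 | (4S)-4-(diphenylmethyl)-1,3-oxazolidin-2-one | O=C1N[C@H](CO1)C(c2ccccc2)c3ccccc3 | starting material
9 | bromoacetyl bromide | BrCC(Br)=O | starting material
10 | (4S)-3-(bromoacetyl)-4-(diphenylmethyl)-1,3-oxazolidin-2-one | O=C1OC[C@H](C(c2ccccc2)c3ccccc3)N1C(=O)CBr | intermediate
11 | diethyl {2-[(4S)-4-(diphenylmethyl)-2-oxo-1,3-oxazolidin-3-yl]-2-oxoethyl}phosphonate | O=C1OC[C@H](C(c2ccccc2)c3ccccc3)N1C(=O)CP(=O)(OCC)OCC | intermediate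
12 | (4S)-4-(diphenylmethyl)-3-[(2E,6S)-6-methyl-6-(triethylsilyloxy)octa-2,7-dienoyl]-1,3-oxazolidin-2-one | C=C[C@@](C)(O[Si](CC)(CC)CC)CC/C=C/C(=O)N1C(=O)OC[C@@H]1C(c2ccccc2)c3ccccc3 | intermediate
13 | 3-iodooxetane | IC1COC1 | starting material
14 | (4S)-4-(diphenylmethyl)-3-[(3R,6S)-6-methyl-3-(oxetan-3-yl)-6-(triethylsilyloxy)oct-7-enoyl]-1,3-oxazolidin-2-one | C=C[C@@](C)(O[Si](CC)(CC)CC)CC[C@@H](C1COC1)CC(=O)N2C(=O)OC[C@@H]2C(c3ccccc3)c4ccccc4 | intermediate
15 | (3R,6S)-6-methyl-3-(oxetan-3-yl)-6-(triethylsilyloxy)oct-7-eneperoxoic acid | C=C[C@@](C)(O[Si](CC)(CC)CC)CC[C@@H](C1COC1)CC(=O)OO | intermediate (not isolated)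
16 | (3R,6S)-6-methyl-3-(oxetan-3-yl)-6-(triethylsilyloxy)oct-7-enoic acid | C=C[C@@](C)(O[Si](CC)(CC)CC)CC[C@@H](C1COC1)CC(=O)O | intermediate
17 | (4R,5R)-5-(hydroxymethyl)-4-[(3S)-3-methyl-3-(triethylsilyloxy)pent-4-en-1-yl]oxan-2-one | O=C1C[C@@H](CC[C@](C)(O[Si](CC)(CC)CC)C=C)[C@H](CO)CO1 | intermediate
18 | (4R,5R)-4-[(3S)-3-hydroxy-3-methylpent-4-en-1-yl]-5-(hydroxymethyl)oxan-2-one | O=C1C[C@@H](CC[C@](C)(O)C=C)[C@H](CO)CO1 | intermediate
19 | (3S,4R)-4-[(3S)-3-hydroxy-3-methylpent-4-en-1-yl]-6-oxooxane-3-carbaldehyde | O=C1C[C@@H](CC[C@](C)(O)C=C)[C@H](C=O)CO1 | intermediate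
20 | allylboronic acid pinacol ester | C=CCB1OC(C)(C)C(C)(C)O1 | starting material
21 | (4R,5S)-5-(1-hydroxybut-3-en-1-yl)-4-[(3S)-3-hydroxy-3-methylpent-4-en-1-yl]oxan-2-one, C11 epimers | O=C1C[C@@H](CC[C@](C)(O)C=C)[C@H](C(O)CC=C)CO1 | intermediate
22 | (4aR,7S,8Z,11aS)-7,11-dihydroxy-7-methyl-4,4a,5,6,7,10,11,11a-octahydro-1H-cyclonona[c]pyran-3-one, C11 epimers | OC1C/C=C\[C@@](C)(O)CC[C@@H]2CC(=O)OC[C@@H]12 | intermediate
23 | (4aR,7S,8Z,11aS)-7-hydroxy-7-methyl-4,4a,5,6,7,10-hexahydro-1H-cyclonona[c]pyran-3,11(11aH)-dione | O=C1C/C=C\[C@@](C)(O)CC[C@@H]2CC(=O)OC[C@@H]12 | intermediate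
24 | (4aR,7S,8Z,11aR)-7-hydroxy-7-methyl-11-methylidene-4,4a,5,6,7,10,11,11a-octahydro-1H-cyclonona[c]pyran-3-one | C=C1C/C=C\[C@@](C)(O)CC[C@@H]2CC(=O)OC[C@@H]12 | intermediate
25 | 3-methylbut-2-enal | CC(C)=CC=O | starting material
26 | vinylmagnesium bromide | C=C[Mg]Br | starting material
27 | rac-5-methylhexa-1,4-dien-3-ol | C=CC(O)C=C(C)C | intermediate
28 | (1S)-1-[(2S)-3,3-dimethyloxiran-2-yl]prop-2-en-1-ol | C=C[C@H](O)[C@@H]1OC1(C)C | intermediate
29 | triethyl({(1S)-1-[(2S)-3,3-dimethyloxiran-2-yl]prop-2-en-1-yl}oxy)silane | C=C[C@H](O[Si](CC)(CC)CC)[C@@H]1OC1(C)C | intermediate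
30 | secondary ozonide of 29 (1,2,4-trioxolane at the former vinyl group) | C1OOC(O1)[C@H](O[Si](CC)(CC)CC)[C@@H]2OC2(C)C | intermediate (not isolated)
31 | (2R)-2-[(2S)-3,3-dimethyloxiran-2-yl]-2-(triethylsilyloxy)acetaldehyde | O=C[C@H](O[Si](CC)(CC)CC)[C@@H]1OC1(C)C | intermediate
32 | β-hydroxy lactone (aldol adduct of 24 and 31; C4 and C12 epimers) | C=C1C/C=C\[C@@](C)(O)CC[C@@H]2C(C(O)[C@H](O[Si](CC)(CC)CC)[C@@H]3OC3(C)C)C(=O)OC[C@@H]12 | intermediate
33 | C12 acetate of 32 | C=C1C/C=C\[C@@](C)(O)CC[C@@H]2C(C(OC(C)=O)[C@H](O[Si](CC)(CC)CC)[C@@H]3OC3(C)C)C(=O)OC[C@@H]12 | intermediate (not isolated)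
34 | (4E,4aS,7S,8Z,11aR)-4-{(2S)-2-[(2S)-3,3-dimethyloxiran-2-yl]-2-(triethylsilyloxy)ethylidene}-7-hydroxy-7-methyl-11-methylidene-4,4a,5,6,7,10,11,11a-octahydro-1H-cyclonona[c]pyran-3-one | C=C1C/C=C\[C@@](C)(O)CC[C@@H]2/C(=C\[C@H](O[Si](CC)(CC)CC)[C@@H]3OC3(C)C)C(=O)OC[C@@H]12 | intermediate
35 | (4E,4aS,7S,8Z,11aR)-4-{(2S)-2-[(2S)-3,3-dimethyloxiran-2-yl]-2-hydroxyethylidene}-7-hydroxy-7-methyl-11-methylidene-4,4a,5,6,7,10,11,11a-octahydro-1H-cyclonona[c]pyran-3-one | C=C1C/C=C\[C@@](C)(O)CC[C@@H]2/C(=C\[C@H](O)[C@@H]3OC3(C)C)C(=O)OC[C@@H]12 | intermediate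
36 | CNP0147265.1 | C=C1C[C@H]2O[C@H]2[C@@](C)(O)CC[C@@H]2/C(=C\[C@H](O)[C@@H]3OC3(C)C)C(=O)OC[C@@H]12 | target

**Step count and risks**

Total step count: 25. Longest linear sequence: 19 steps (geraniol to the target: steps 1–5, 8–17, 22–25).

Steps most likely to fail:

1. Step 15 (ring-closing metathesis). Cross-metathesis oligomerization at the unhindered allyl terminus may outrun closure of the strained nine-membered ring, or the hindered C8 vinyl group may fail to engage. The fallback replaces olefin metathesis by carbonyl coupling. Starting from 21, both hydroxyls would be silylated (Et3SiOTf, 2,6-lutidine) to the bis(triethylsilyl) ether F1. Both terminal alkenes would be cleaved (O3; PPh3) to the dialdehyde F2. The C8=C9 bond would then be made by intramolecular McMurry coupling with low-valent titanium (TiCl3(DME)1.5, Zn–Cu, DME, reflux, slow addition) to the silylated Z-cyclononene F3, and HF·pyridine would return the route to 22.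

2. Step 19 (kinetic resolution). The cis-methyl group on the reacting alkene may lower the rate difference between the enantiomers and the erythro preference, which would erode the enantiomeric purity of the epoxy alcohol. The fallback sets C14 first and C13 second. 3-Methylbut-2-en-1-ol (CC(C)=CCO) would be epoxidized (Ti(OiPr)4, L-(+)-diethyl tartrate, t-BuOOH) to [(2S)-3,3-dimethyloxiran-2-yl]methanol F4 and oxidized (Dess–Martin periodinane) to (2R)-3,3-dimethyloxirane-2-carbaldehyde F5. Addition of 26 at −78 °C should favor the erythro alcohol by Felkin–Anh attack anti to the epoxide C–O bond; after chromatographic removal of the C13 epimer the route is rejoined at 28.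

3. Step 23 (elimination). The Z-alkylidene isomer may form, or the product may be deprotonated at C13 with opening of the adjacent epoxide. The fallback replaces aldol–elimination by a direct olefination. Starting from 24, LiN(iPr)2 and (EtO)2P(O)Cl followed by more LiN(iPr)2 (enol phosphate to α-phosphonate shift) would give the α-(diethoxyphosphoryl) lactone F6. Horner–Wadsworth–Emmons reaction of F6 with 31 (LiCl, DBU, MeCN) would lead directly to 34.

**Further compounds**

F1 | step 15 | bis(triethylsilyl) ether of 21 | O=C1C[C@@H](CC[C@](C)(O[Si](CC)(CC)CC)C=C)[C@H](C(O[Si](CC)(CC)CC)CC=C)CO1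
F2 | step 15 | dialdehyde from double ozonolysis of F1 | O=C1C[C@@H](CC[C@](C)(O[Si](CC)(CC)CC)C=O)[C@H](C(O[Si](CC)(CC)CC)CC=O)CO1
F3 | step 15 | bis(triethylsilyl) ether of 22 | CC[Si](CC)(CC)OC1C/C=C\[C@@](C)(O[Si](CC)(CC)CC)CC[C@@H]2CC(=O)OC[C@@H]12
F4 | step 19 | [(2S)-3,3-dimethyloxiran-2-yl]methanol | OC[C@@H]1OC1(C)C
F5 | step 19 | (2R)-3,3-dimethyloxirane-2-carbaldehyde | O=C[C@@H]1OC1(C)C
F6 | step 23 | 4-(diethoxyphosphoryl) derivative of 24 | C=C1C/C=C\[C@@](C)(O)CC[C@@H]2C(P(=O)(OCC)OCC)C(=O)OC[C@@H]12
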